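**Assumption:** the target has no stereocentre and no stereogenic double bond (its only non-aromatic C=C is endocyclic), so it is achiral and needs no stereocontrol.

## Retrosynthetic overview

1. The pyran C3=C4 bond is cut by an intramolecular aldol condensation, giving an ortho-formyl benzyl phenacyl ether.
2. That benzaldehyde comes from dehydrogenation of a 1,4-cyclohexadiene, itself the Diels–Alder adduct of a keto-ynal with 2,3-dimethoxybuta-1,3-diene.
3. Oxidation to the ynal, [4+2], aromatisation and aldol closure are run in one flask from the propargylic alcohol.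
4. The hydroxy-alkynyl phenacyl ether comes from a Weinreb amide and 2,4-dimethoxyphenyllithium; the Weinreb ether comes from but-2-yne-1,4-diol and 2-chloro-N-methoxy-N-methylacetamide.
5. Ring order: the 2,4-dimethoxyphenyl ring is bought; the dimethoxybenzo ring ([4+2]/aromatisation) and then the pyran ring (aldol) are formed in the same operation.

## Route

**Step 1**
Reactants: 1 but-2-yne-1,4-diol; 2 2-chloro-N-methoxy-N-methylacetamide
Product: 3 2-[(4-hydroxybut-2-yn-1-yl)oxy]-N-methoxy-N-methylacetamide
Conditions: 1 (4 equiv), NaH (1.05 equiv relative to 2), THF/DMF, 0 °C; then 2 (1 equiv), 0 °C → rt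
Reagents that add atoms: none
Why: Williamson ether synthesis, in which the primary propargylic alkoxide displaces chloride from the α-chloro Weinreb amide by SN2 and the fourfold excess of symmetric diol (washed out with water) keeps the bis-ether low; no stereocentre is formed.

**Step 2**
Reactants: 3 2-[(4-hydroxybut-2-yn-1-yl)oxy]-N-methoxy-N-methylacetamide; 4 1-bromo-2,4-dimethoxybenzene
Product: 6 1-(2,4-dimethoxyphenyl)-2-[(4-hydroxybut-2-yn-1-yl)oxy]ethan-1-one, via (2,4-dimethoxyphenyl)lithium 5 (not isolated)
Conditions: 4 (2.3 equiv), n-BuLi (2.2 equiv), THF, −78 °C; then 3 (1 equiv), −78 → −30 °C; aq NH4Cl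
Reagents that add atoms: none
Why: Br/Li exchange fixes the 2,4-dimethoxy pattern of the aryllithium, and the Weinreb ketone synthesis stops at the ketone because the chelated tetrahedral adduct survives until quench (the first equivalent of 5 only deprotonates the OH); no stereocentre is formed.

**Step 3**
Reactants: 6 1-(2,4-dimethoxyphenyl)-2-[(4-hydroxybut-2-yn-1-yl)oxy]ethan-1-one; 7 2,3-dimethoxybuta-1,3-diene
Product: 11 (2,4-dimethoxyphenyl)(6,7-dimethoxy-1H-isochromen-3-yl)methanone, via 4-[2-(2,4-dimethoxyphenyl)-2-oxoethoxy]but-2-ynal 8 (not isolated), via 2-{[2-(2,4-dimethoxyphenyl)-2-oxoethoxy]methyl}-4,5-dimethoxycyclohexa-1,4-diene-1-carbaldehyde 9 (not isolated), via 2-{[2-(2,4-dimethoxyphenyl)-2-oxoethoxy]methyl}-4,5-dimethoxybenzaldehyde 10 (not isolated)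
Conditions: activated MnO2 (20 equiv), 7 (3 equiv), 4 Å MS, PhMe, rt 2 h then 90 °C (sealed), 16 h; cool to rt, DBU (0.5 equiv), 2 h; filter through Celite
Reagents that add atoms: none
Why: Proposed new method: a one-flask merger of four individually known events — MnO2 oxidation of the propargylic alcohol to ynal 8 (as in tandem MnO2 oxidation/trapping), normal-demand Diels–Alder of the LUMO-lowered ynal with the symmetric electron-rich diene 7 (no regiochemistry to control) to skipped diene 9, MnO2 dehydrogenative aromatisation of 9 to benzaldehyde 10, and DBU-mediated intramolecular aldol (Knoevenagel-type) condensation of the only enolisable position (ArCO–CH2–O) onto the non-enolisable ortho aldehyde with E1cB loss of water to close the pyran; the closest known reaction types are Diels–Alder/oxidative-aromatisation benzannulation of activated alkynes with 2,3-dialkoxybutadienes and Rap–Stoermer-type base cyclisation of ortho-formylaryl phenacyl ethers; no stereocentre is formed.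

## Compound list

1 | but-2-yne-1,4-diol | OCC#CCO | starting material
2 | 2-chloro-N-methoxy-N-methylacetamide | CON(C)C(=O)CCl | starting material
3 | 2-[(4-hydroxybut-2-yn-1-yl)oxy]-N-methoxy-N-methylacetamide | CON(C)C(=O)COCC#CCO | intermediate
4 | 1-bromo-2,4-dimethoxybenzene | COc1ccc(Br)c(OC)c1 | starting material
5 | (2,4-dimethoxyphenyl)lithium | [Li]c1ccc(OC)cc1OC | intermediate (not isolated)
6 | 1-(2,4-dimethoxyphenyl)-2-[(4-hydroxybut-2-yn-1-yl)oxy]ethan-1-one | COc1ccc(C(=O)COCC#CCO)c(OC)c1 | intermediate
7 | 2,3-dimethoxybuta-1,3-diene | C=C(OC)C(OC)=C | starting material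
8 | 4-[2-(2,4-dimethoxyphenyl)-2-oxoethoxy]but-2-ynal | COc1ccc(C(=O)COCC#CC=O)c(OC)c1 | intermediate (not isolated)
9 | 2-{[2-(2,4-dimethoxyphenyl)-2-oxoethoxy]methyl}-4,5-dimethoxycyclohexa-1,4-diene-1-carbaldehyde | COC1=C(OC)CC(COCC(=O)c2ccc(OC)cc2OC)=C(C=O)C1 | intermediate (not isolated)
10 | 2-{[2-(2,4-dimethoxyphenyl)-2-oxoethoxy]methyl}-4,5-dimethoxybenzaldehyde | COc1cc(C=O)c(COCC(=O)c2ccc(OC)cc2OC)cc1OC | intermediate (not isolated)
11 | (2,4-dimethoxyphenyl)(6,7-dimethoxy-1H-isochromen-3-yl)methanone | COc1ccc(C(=O)C2=Cc3cc(OC)c(OC)cc3CO2)c(OC)c1 | target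

## Step count and risks

Total steps: 3. Longest linear sequence: 3 (1 → 3 → 6 → 11).

**Most likely to fail, in order: step 3, step 1, step 2.**

**Step 3.** The ynal may degrade before it is trapped, the thermal [4+2] may be slow, the bis-enol ether 9 may hydrolyse, or MnO2 may over-oxidise C1 of the product. The fallback sets out from 6 (with 7) and comes back to the route at 9. Instead of activating the alkyne as an ynal, the unactivated alkyne of 6 is joined to diene 7 by a cobalt-catalysed neutral [4+2] (CoBr2(dppe), Zn, ZnI2, CH2Cl2, rt). This gives the allylic alcohol 1-(2,4-dimethoxyphenyl)-2-{[2-(hydroxymethyl)-4,5-dimethoxycyclohexa-1,4-dien-1-yl]methoxy}ethan-1-one F1. MnO2 in CH2Cl2 at rt then oxidises the allylic alcohol of F1 to dienal 9, which is aromatised by warm MnO2 to 10 and closed with DBU to 11 as in the main route.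

**Step 1.** Mono-alkylation of the poorly soluble symmetric diol may give bis-ether and low conversion. The fallback sets out from 1 and comes back at 3. The diol is desymmetrised first (NaH 1 equiv, then TBSCl, THF) to 4-[(tert-butyldimethylsilyl)oxy]but-2-yn-1-ol F2. F2 is alkylated with 2 (NaH, THF) to 2-({4-[(tert-butyldimethylsilyl)oxy]but-2-yn-1-yl}oxy)-N-methoxy-N-methylacetamide F3, and TBAF in THF releases 3.

**Step 2.** Aryllithium addition in the presence of the lithium alkoxide may stall or deprotonate the α-alkoxy CH2. The fallback sets out from 1 and comes back at 6. It forms the C–O bond instead of the C–C bond. Commercial 2,4-dimethoxybenzoyl chloride (COc1ccc(C(Cl)=O)c(OC)c1) is treated with TMSCHN2 (THF/MeCN, 0 °C) to give 2-diazo-1-(2,4-dimethoxyphenyl)ethan-1-one F4. Rh2(OAc)4 (1 mol %) with excess 1 then gives 6 directly by carbenoid O–H insertion.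

## Further compounds

F1 | step 3 | 1-(2,4-dimethoxyphenyl)-2-{[2-(hydroxymethyl)-4,5-dimethoxycyclohexa-1,4-dien-1-yl]methoxy}ethan-1-one | COC1=C(OC)CC(COCC(=O)c2ccc(OC)cc2OC)=C(CO)C1
F2 | step 1 | 4-[(tert-butyldimethylsilyl)oxy]but-2-yn-1-ol | CC(C)(C)[Si](C)(C)OCC#CCO
F3 | step 1 | 2-({4-[(tert-butyldimethylsilyl)oxy]but-2-yn-1-yl}oxy)-N-methoxy-N-methylacetamide | CON(C)C(=O)COCC#CCO[Si](C)(C)C(C)(C)C
F4 | step 2 | 2-diazo-1-(2,4-dimethoxyphenyl)ethan-1-one | COc1ccc(C(=O)C=[N+]=[N-])c(OC)c1
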